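The route rests on disconnecting the furanone at C1–C2 and at O–C10. In the precursor, C1 is tied to O6 as a seven-membered lactone that is not part of the target, C10 carries a tertiary bromide, and the cis C4=C5 bond holds the C3 methyl ketone next to this lactone. Enolisation at C2 should start an O6-to-C2 acyl shift that expands the lactone to the ten-membered carbocycle C1–C10. The β-diketonate oxygen on C3 then displaces bromide at C10 with inversion and closes the furanone ring (O, C10, C1, C2, C3). One operation thus forms the carbocycle and the furanone and frees O6 for the last esterification.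

Key step: step 12

Remark: atom labels C1 to C15 follow germacranolide numbering of the target (C1 furanone carbonyl, C2=C3 furanone olefin, C4=C5 the Z olefin with methyl C15, C6 ester carbinol, C7, C8 lactone carbinol, C9, C10 quaternary carbon with methyl C14, C11 to C13 methylene lactone); O6 and O8 are the oxygens on C6 and C8.

Step 1
Reactants: 1 tert-butyl propionate; 2 allyl bromide
Product: 3 tert-butyl 2-methylpent-4-enoate (racemic)
Conditions: LiN(iPr)2, THF, −78 °C; then 2, −78 to 0 °C
Reagents that add atoms: none
Why: Ester enolate alkylation with an allylic bromide should give the C1/C10/C9/C8 chain; C10 is left racemic because it is set in step 6.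

Step 2
Reactants: 3
Product: 4 tert-butyl 2-methyl-4-oxobutanoate (racemic)
Conditions: O3, CH2Cl2, −78 °C; then PPh3
Reagents that add atoms: ozone, O=[O+][O-]
Why: Ozonolysis with reductive work-up should cleave the terminal olefin to the C8 aldehyde.

Step 3
Reactants: 4; 5 methyl 2-{[(tert-butoxycarbonyl)oxy]methyl}prop-2-enoate
Product: 7 tert-butyl 2-methyl-3-[(2S)-4-methylidene-5-oxooxolan-2-yl]propanoate (C8 S, both C10 epimers), via hydroxy diester 6 (not isolated)
Conditions: [Ir(cod)Cl]2 (cat.), (R)-SEGPHOS (cat.), 4-chloro-3-nitrobenzoic acid (cat.), Cs2CO3 (cat.), 2-propanol, THF, 60 °C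
Reagents that add atoms: none
Why: Iridium-catalysed transfer-hydrogenative 2-(alkoxycarbonyl)allylation of the aldehyde should give the homoallylic alcohol, which lactonises in the flask; the C8 carbinol is set by the chiral ligand (reagent control, the ligand enantiomer that gives 8S being used).

Step 4
Reactants: 7
Product: 8 2-methyl-3-[(2S)-4-methylidene-5-oxooxolan-2-yl]propanoic acid
Conditions: CF3CO2H, CH2Cl2, 23 °C
Reagents that add atoms: none
Why: Acidolysis of the tert-butyl ester should free the C1 acid without touching the methylene lactone.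

Step 5
Reactants: 8
Product: 11 (3aS,7aS)-6-methyl-3-methylidenetetrahydro-2H-furo[3,2-b]pyran-2,5(3H)-dione (cis-fused bis-lactone with a C1–O–C7 δ-lactone, both C10 epimers), via dibromide 9 (not isolated), via bromomethylbutenolide acid 10 (not isolated)
Conditions: Br2, CH2Cl2, 0 °C; then Et3N, 0 to 23 °C
Reagents that add atoms: none
Why: Bromine addition to the exocyclic olefin and loss of HBr should give the 3-(bromomethyl)butenolide, whose carboxylate adds to C7 and expels bromide (SN2′ lactonisation, as known for Morita–Baylis–Hillman bromides); the tether allows only the cis ring fusion, so the temporary C7 centre is set by C8.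

Step 6
Reactants: 11
Product: 12 (3aS,6S,7aS)-6-bromo-6-methyl-3-methylidenetetrahydro-2H-furo[3,2-b]pyran-2,5(3H)-dione
Conditions: LiN(SiMe3)2, THF, −78 °C; then BrCl2C–CCl2Br, −78 °C
Reagents that add atoms: 1,2-dibromo-1,1,2,2-tetrachloroethane, BrC(Cl)(Cl)C(Cl)(Cl)Br
Why: Only C10 can be enolised, and electrophilic bromination of the lactone enolate should occur on the convex face of the cis-fused bicycle (the face of the two ring-fusion hydrogens), which sets C10 as S from either epimer of 11.

Step 7
Reactants: 12
Product: 13 (2S)-2-bromo-3-[(2S)-4-(bromomethyl)-5-oxo-2,5-dihydrofuran-2-yl]-2-methylpropanoic acid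
Conditions: HBr (33 % in AcOH), CH2Cl2, 0 °C
Reagents that add atoms: hydrogen bromide, Br
Why: SN2′ opening of the allylic (Morita–Baylis–Hillman-type) ester by bromide at C13 should release the C1 acid and the 3-(bromomethyl)butenolide; the temporary C7 centre disappears while C8 and C10 are untouched.

Step 8
Reactants: 14 (2Z)-3-methylpent-2-en-4-yn-1-ol
Product: 15 (2Z)-3-methylpent-2-en-4-ynal
Conditions: Dess–Martin periodinane, CH2Cl2, 0 °C
Reagents that add atoms: none
Why: Dess–Martin oxidation of the allylic alcohol should give the enal without Z/E isomerisation.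

Step 9
Reactants: 13; 15
Product: 16 (2S)-2-bromo-3-{(2S,3S)-3-[(1R,2Z)-1-hydroxy-3-methylpent-2-en-4-yn-1-yl]-4-methylidene-5-oxooxolan-2-yl}-2-methylpropanoic acid
Conditions: In powder, THF/aq. NH4Cl, 23 °C
Reagents that add atoms: none
Why: Indium-mediated Barbier allylation should join C7 to the aldehyde carbon C6 with allylic transposition to the methylene lactone; C7 is attacked anti to the C8 side chain and the chair (Zimmerman–Traxler) transition state of the ring-locked E-type allylindium should give the 6,7-anti adduct, so C8 sets C7 and C6.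

Step 10
Reactants: 16
Product: 17 (6R,7R,8S,10S)-enyne bromo bis-lactone (seven-membered C1–O6 lactone fused at C7–C8 to the α-methylene-γ-lactone; C6 carries the (1Z)-2-methylbut-1-en-3-yn-1-yl group)
Conditions: 2-methyl-6-nitrobenzoic anhydride, DMAP, Et3N, CH2Cl2 (high dilution), 23 °C
Reagents that add atoms: none
Why: Mixed-anhydride (Shiina) lactonisation should acylate O6 with the C1 acid and close the seven-membered lactone with retention at C6; acylation also blocks cycloisomerisation of the (Z)-enynol to a furan.

Step 11
Reactants: 17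
Product: 18 (6R,7R,8S,10S)-bromo bis-lactone methyl ketone (as 17, with the (1Z)-2-methyl-3-oxobut-1-en-1-yl group on C6)
Conditions: Ph3PAuNTf2 (cat.), 1,4-dioxane/H2O, 40 °C
Reagents that add atoms: water, O
Why: Gold-catalysed Markovnikov hydration of the terminal alkyne should give the C3 methyl ketone and leave the Z olefin and the tertiary bromide untouched.

Step 12
Reactants: 18
Product: 20 (4Z,6R,7S,8S,10R)-6-hydroxy-3,10-epoxy-1-oxogermacra-2,4,11(13)-trien-12,8-olide (the C6 alcohol of the target), via ten-membered bromo diketone 19 (not isolated)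
Conditions: LiN(SiMe3)2 (1.1 equiv), THF, −78 to −20 °C; then DMPU, 23 °C; AcOH quench
Reagents that add atoms: none
Why: Proposed new method: LiN(SiMe3)2 should remove a C2 proton of the methyl ketone, the enolate carbon should attack the lactone carbonyl C1 through a seven-membered transition state made possible by the cis C4=C5 bond, and collapse of the bicyclic tetrahedral alkoxide should cleave C1–O6, so that the seven-membered lactone is expanded by three atoms to the ten-membered carbocycle 19 (β-diketonate and C6 alkoxide), whose C3 oxygen then displaces the tertiary bromide at C10. The closest known reactions are the Baker–Venkataraman O-to-C acyl transfer and Claisen-type side-chain-insertion ring expansions for the first bond, and the base-induced closure of γ-bromo-β-diketones to 3(2H)-furanones for the second. The carbocycle is closed by ring expansion, not by end-to-end ten-ring closure, and the furanone by 5-exo-tet O-alkylation. C10 is the only new stereocentre: backside attack should invert the (10S)-bromide set in step 6 to the (10R)-ether, while C6, C7 and C8 are not touched. The step needs C-acylation from C2 rather than γ-deprotonation, loss of HBr or attack on the methylene lactone, which the hindered amide base at low temperature and the cis olefin holding the enolate next to C1 should secure; O- rather than C-alkylation at C10 follows because only the oxygen can reach C10 in a five-membered ring. One equivalent of base should suffice because the released alkoxide deprotonates the β-diketone.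

Step 13
Reactants: 21 (2E)-2-methylbut-2-en-1-ol
Product: 22 [(2R,3R)-2,3-dimethyloxiran-2-yl]methanol
Conditions: Ti(OiPr)4, D-(−)-diethyl tartrate, tBuOOH, 4 Å molecular sieves, CH2Cl2, −20 °C
Reagents that add atoms: tert-butyl hydroperoxide, CC(C)(C)OO
Why: Sharpless asymmetric epoxidation, in which the tartrate sets both epoxide centres (reagent control) and the E olefin gives the cis-dimethyl epoxide.

Step 14
Reactants: 22
Product: 23 (2S,3R)-2,3-dimethyloxirane-2-carboxylic acid
Conditions: TEMPO (cat.), PhI(OAc)2, MeCN/H2O, 23 °C
Reagents that add atoms: water, O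
Why: Oxoammonium oxidation of the primary alcohol through the aldehyde hydrate should give the acid without opening the epoxide (the descriptor at C2 changes by priority only).

Step 15
Reactants: 20; 23
Product: 24 the target, the O6 (2S,3R)-2,3-dimethyloxirane-2-carboxylate of 20 (4Z,6R,7R,8S,10R)
Conditions: 2,4,6-trichlorobenzoyl chloride, Et3N, THF; then 20, DMAP, toluene, 23 °C
Reagents that add atoms: none
Why: Yamaguchi esterification should acylate the hindered C6 alcohol with the α-quaternary epoxy acid under mild conditions that spare the methylene lactone, the furanone and the epoxide.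

Compound list
1 | tert-butyl propionate | CCC(=O)OC(C)(C)C | starting material
2 | allyl bromide | C=CCBr | starting material
3 | tert-butyl 2-methylpent-4-enoate (racemic) | C=CCC(C)C(=O)OC(C)(C)C | intermediate
4 | tert-butyl 2-methyl-4-oxobutanoate (racemic) | O=CCC(C)C(=O)OC(C)(C)C | intermediate
5 | methyl 2-{[(tert-butoxycarbonyl)oxy]methyl}prop-2-enoate | C=C(COC(=O)OC(C)(C)C)C(=O)OC | starting material
6 | 7-tert-butyl 1-methyl (4S)-4-hydroxy-6-methyl-2-methylideneheptanedioate | C=C(C[C@@H](O)CC(C)C(=O)OC(C)(C)C)C(=O)OC | intermediate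
7 | tert-butyl 2-methyl-3-[(2S)-4-methylidene-5-oxooxolan-2-yl]propanoate | C=C1C(=O)O[C@@H](CC(C)C(=O)OC(C)(C)C)C1 | intermediate
8 | 2-methyl-3-[(2S)-4-methylidene-5-oxooxolan-2-yl]propanoic acid | C=C1C(=O)O[C@@H](CC(C)C(O)=O)C1 | intermediate
9 | 3-[(2S)-4-bromo-4-(bromomethyl)-5-oxooxolan-2-yl]-2-methylpropanoic acid | BrCC1(Br)C(=O)O[C@@H](CC(C)C(O)=O)C1 | intermediate
10 | 3-[(2S)-4-(bromomethyl)-5-oxo-2,5-dihydrofuran-2-yl]-2-methylpropanoic acid | O=C1O[C@@H](CC(C)C(O)=O)C=C1CBr | intermediate
11 | (3aS,7aS)-6-methyl-3-methylidenetetrahydro-2H-furo[3,2-b]pyran-2,5(3H)-dione | C=C1C(=O)O[C@H]2CC(C)C(=O)O[C@@H]12 | intermediate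
12 | (3aS,6S,7aS)-6-bromo-6-methyl-3-methylidenetetrahydro-2H-furo[3,2-b]pyran-2,5(3H)-dione | C=C1C(=O)O[C@H]2C[C@](C)(Br)C(=O)O[C@@H]12 | intermediate
13 | (2S)-2-bromo-3-[(2S)-4-(bromomethyl)-5-oxo-2,5-dihydrofuran-2-yl]-2-methylpropanoic acid | O=C1O[C@@H](C[C@](C)(Br)C(O)=O)C=C1CBr | intermediate
14 | (2Z)-3-methylpent-2-en-4-yn-1-ol | C#C/C(C)=C\CO | starting material
15 | (2Z)-3-methylpent-2-en-4-ynal | C#C/C(C)=C\C=O | intermediate
16 | (2S)-2-bromo-3-{(2S,3S)-3-[(1R,2Z)-1-hydroxy-3-methylpent-2-en-4-yn-1-yl]-4-methylidene-5-oxooxolan-2-yl}-2-methylpropanoic acid | C=C1C(=O)O[C@@H](C[C@](C)(Br)C(O)=O)[C@@H]1[C@H](O)/C=C(/C)C#C | intermediate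
17 | (6R,7R,8S,10S)-enyne bromo bis-lactone (seven-membered C1–O6 lactone fused to the α-methylene-γ-lactone; (1Z)-2-methylbut-1-en-3-yn-1-yl on C6) | C=C1C(=O)O[C@H]2C[C@](C)(Br)C(=O)O[C@H](/C=C(/C)C#C)[C@H]12 | intermediate
18 | (6R,7R,8S,10S)-bromo bis-lactone methyl ketone ((1Z)-2-methyl-3-oxobut-1-en-1-yl on C6) | C=C1C(=O)O[C@H]2C[C@](C)(Br)C(=O)O[C@H](/C=C(/C)C(C)=O)[C@H]12 | intermediate
19 | (4Z,6R,7S,8S,10S)-10-bromo-6-hydroxy-1,3-dioxogermacra-4,11(13)-dien-12,8-olide (lithium salt in the flask) | C=C1C(=O)O[C@H]2C[C@](C)(Br)C(=O)CC(=O)/C(C)=C\[C@@H](O)[C@H]12 | intermediate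
20 | (4Z,6R,7S,8S,10R)-6-hydroxy-3,10-epoxy-1-oxogermacra-2,4,11(13)-trien-12,8-olide | C=C1C(=O)O[C@H]2C[C@@]3(C)OC(=CC3=O)/C(C)=C\[C@@H](O)[C@H]12 | intermediate
21 | (2E)-2-methylbut-2-en-1-ol | C/C=C(\C)CO | starting material
22 | [(2R,3R)-2,3-dimethyloxiran-2-yl]methanol | OC[C@@]1(C)O[C@@H]1C | intermediate
23 | (2S,3R)-2,3-dimethyloxirane-2-carboxylic acid | OC(=O)[C@@]1(C)O[C@@H]1C | intermediate
24 | target, O6 (2S,3R)-2,3-dimethyloxirane-2-carboxylate of 20 | C=C1C(=O)O[C@H]2C[C@@]3(C)OC(=CC3=O)/C(C)=C\[C@@H](OC(=O)[C@@]3(C)O[C@@H]3C)[C@H]12 | target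

Total step count: 15. Longest linear sequence: 12 steps (steps 1 to 7, 9 to 12 and 15).

Steps most likely to fail

1. Step 12 (proposed new method). The acyl shift may stall at the strained bicyclic tetrahedral stage. It may also be outrun by loss of HBr, by γ-deprotonation, or by translactonisation of the freed C6 alkoxide onto C12. Fallback with known chemistry, setting out from 13 and 14 and coming back at 20: alcohol 14 is silylated (tBuMe2SiCl, imidazole) to the silyl ether F1, and its alkyne is hydrated (Ph3PAuNTf2, wet dioxane) to the (Z)-methyl ketone F2. Acid 13 is converted with SOCl2 into the acid chloride F3. Soft enolisation of F2 (MgBr2·OEt2, iPr2NEt, CH2Cl2) and C-acylation by F3 should give the bromo diketone F4. On warming this should close to the furanone silyl ether F5, forming the same two bonds between separate fragments with inversion at C10. HF·pyridine should free the allylic alcohol F6 and Dess–Martin oxidation should give the enal F7. Intramolecular indium Barbier allylation at high dilution (C7 onto C6) should then close the ten-membered ring to 20.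

2. Step 9. The allylation may show poor or inverted relative selectivity at C6, and the (Z)-enynol product may cycloisomerise to a furan under the Lewis-acidic indium salts. Fallback, setting out from 13 and 15 and coming back at 17: the C6 epimer F8, separated from 16 or formed as the main adduct, is closed by Mitsunobu lactonisation (PPh3, DIAD, toluene, high dilution). This forms the C6–O bond by displacement with inversion and so converges on 17, while any 16 is taken through step 10.

3. Step 5. Loss of HBr may go toward the bromomethylene lactone, and the carboxylate may be alkylated between molecules instead of closing the bis-lactone. Fallback, setting out from 8 and coming back at 11: 8 is isomerised (RhCl3·3H2O cat., EtOH, heat) to the endocyclic butenolide acid F9. Wohl–Ziegler bromination of the allylic methyl (NBS, AIBN, PhCF3, reflux) should give 10, which is isolated and closed to 11 with NaHCO3 in DMF.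

Further compounds
F1 | step 12 | tert-butyldimethylsilyl ether of 14 | C#C/C(C)=C\CO[Si](C)(C)C(C)(C)C
F2 | step 12 | (3Z)-5-[(tert-butyldimethylsilyl)oxy]-3-methylpent-3-en-2-one | CC(=O)/C(C)=C\CO[Si](C)(C)C(C)(C)C
F3 | step 12 | acid chloride of 13 | O=C1O[C@@H](C[C@](C)(Br)C(Cl)=O)C=C1CBr
F4 | step 12 | (10S)-bromo diketone from F2 and F3 | O=C1O[C@@H](C[C@](C)(Br)C(=O)CC(=O)/C(C)=C\CO[Si](C)(C)C(C)(C)C)C=C1CBr
F5 | step 12 | (10R)-furanone silyl ether | O=C1O[C@@H](C[C@@]2(C)OC(=CC2=O)/C(C)=C\CO[Si](C)(C)C(C)(C)C)C=C1CBr
F6 | step 12 | (10R)-furanone allylic alcohol | O=C1O[C@@H](C[C@@]2(C)OC(=CC2=O)/C(C)=C\CO)C=C1CBr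
F7 | step 12 | (10R)-furanone enal | O=C1O[C@@H](C[C@@]2(C)OC(=CC2=O)/C(C)=C\C=O)C=C1CBr
F8 | step 9 | C6 epimer of 16 | C=C1C(=O)O[C@@H](C[C@](C)(Br)C(O)=O)[C@@H]1[C@@H](O)/C=C(/C)C#C
F9 | step 5 | 2-methyl-3-[(2S)-4-methyl-5-oxo-2,5-dihydrofuran-2-yl]propanoic acid | O=C1O[C@@H](CC(C)C(O)=O)C=C1C
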